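Readings and results come from a simulation from invented constants; the scatter is artificial.

In percent of the substrate charged, what I watch in this flask is how fast first product is used against how fast it is made.

| flask | substrate | partner | remark | time |
|---|---|---|---|---|
| delta | 23 mM | 2 equiv | the very flask that is asked about, followed so far |  |
| gamma | 23 mM | 1 equiv | run made earlier |  |
| flask | 23 mM | 2.00 equiv |  | 20 min |

| run | time / min | substrate / % | first product / % | double product / % |
|---|---|---|---|---|
| delta | 1.50 | 38.1 | 45.5 | 7.6 |
| delta | 3.00 | 20.8 | 47.2 | 9.2 |
| delta | 5.00 | 11.5 | 41.9 | 6.7 |
| delta | 6.00 | 9.9 | 39.7 | 5.6 |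
| delta | 8.00 | 7.1 | 34.7 | 3.7 |
| gamma | 1.00 | 70.3 | 26.7 | 1.7 |
| gamma | 2.00 | 55.7 | 37.0 | 3.4 |
| gamma | 4.00 | 41.7 | 44.4 | 3.3 |
| gamma | 8.00 | 32.3 | 47.0 | 1.4 |
| gamma | 15.0 | 28.1 | 47.6 | 0 |

(readings scatter by 0.3 percentage points)

1. how much substrate there is at 20 min, in percent of the substrate charged
2. how much first product there is at 20 min, in percent of the substrate charged
3. how much double product there is at 20 min, in percent of the substrate charged
4. how much tris adduct there is at 20 min, in percent of the substrate charged

If each step goes as the product of its two reactants, partner stands in both rates and cancels from their ratio. The use ratio is then a factor times first product over substrate. I read 0.547 from the gamma run between 8.00 min and 15.0 min, though first product rose there by 0.6 percentage points, not far above the scatter of 0.3 points. I take this as a reading of the selectivity factor, the second step's rate constant over the first's. With x the fraction of substrate left, first product is x raised to the factor, minus x, over one minus the factor.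

In the delta run, this same flask, the use ratio goes from 0.654 at 1.50 min to 1.24 at 3.00 min, so by these readings first product peaks between them. By 8.00 min it is 2.67, and first product is used faster than it is made.

Two extremes bracket this flask at 20 min. Stop the partner at 8.00 min, and substrate stays at 7.1% with first product at 34.7%. Hold the decay of 0.166 min⁻¹ from the last readings, and substrate reaches 0.966% with first product 15.3%. The decay read between 1.50 min and 3.00 min was 0.404 min⁻¹, higher than that, so I take partner as declining and commit to the geometric middle: substrate 2.62%, first product 24.3%, use ratio 5.08.

The forecast, projecting “with declining partner, slightly buffered by idle release”, gives substrate 2.2%, first product 20.5%, double product 1% and tris adduct 14%.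

The flask gives substrate 2.37%, first product 22.2%, double product 0.881% and tris adduct 13.1%.

    substrate + partner → first product (k = 0.300 M⁻¹ s⁻¹)
    partner + first product → double product (k = 0.170 M⁻¹ s⁻¹)
    partner + double product → tris adduct (k = 0.210 M⁻¹ s⁻¹)
    partner + tris adduct ⇌ idle adduct, settled at all times (K = 14.0 M⁻¹)
    double product → decomposed reagent (k = 0.0140 s⁻¹)

With the factor as read, these values put the use ratio in this flask at 5.13. In the neighbouring flask, charged with 1.20 equiv of partner, substrate stands at 19.1% at 20 min, and partner at 1.02% of its own charge. The same factor there gives a use ratio of 1.32 and a first product of 47.1%; that flask holds 46.3%.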